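You want the amount of target in the ash flask at 8.0 min, and whether blue or teal raises it.

| flask | substrate | gas phase | remark | time |
|---|---|---|---|---|
| ash | 10 mM | 2 mM (held) | the very flask that is asked about, followed so far |  |
| larch | 5 mM | 2 mM (held) | run made earlier |  |
| flask | 10 mM | 2.0 mM (held) |  | 8.0 min |

| run | time / min | target / % |
|---|---|---|
| ash | 0.200 | 0.5 |
| ash | 0.667 | 0.5 |
| ash | 1.00 | 1.8 |
| ash | 1.50 | 2.7 |
| ash | 2.50 | 5.1 |
| ash | 3.00 | 6.3 |
| ash | 4.00 | 7.8 |
| larch | 0.250 | 0 |
| larch | 0.417 | 0.3 |
| larch | 0.667 | 0.8 |
| larch | 0.833 | 1.3 |
| larch | 1.33 | 1.8 |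
| larch | 2.00 | 4.2 |
| larch | 3.00 | 7.8 |

(scatter of a reading: 0.3 percentage points)

- at the start none of the gas is dissolved
- steps under discussion: gas phase <-> dissolved gas; substrate + dissolved gas <-> target; substrate -> side product; target <-> isomer of the product; dissolved gas + target -> over-reaction product

- blue: doubling the saturation concentration of gas phase, all else as stated
- teal: doubling the transfer coefficient of the gas phase, all else as stated

- amount of target at 8.0 min, in percent of the substrate charged
- the change that raises the amount of target at 8.0 min, in percent of the substrate charged most ("none" if none brings more than 2 percentage points) (blue / teal / none)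
- amount of target at 8.0 min, in percent of the substrate charged, after blue

From 1.00 min to 4.00 min the ash flask gains target at 0.200 mM min⁻¹, its absolute rate of target formation, while the larch flask, with half the substrate, gains 0.180 mM min⁻¹ over its last readings. As readings, these make the apparent order in [substrate] 0.155, but each reading behind that figure carries a scatter of 0.3 percentage points, so I keep it as a reading, draw no step from it, and carry on the ash flask's own rate. Carried straight on, my reckoning puts the ash flask at 16.0 % of target at 8.0 min, though that line was read over only 3.00 min.

The forecast gives 15 % (13 % to 16.5 %), names blue as best, and expects 28 % (23 % to 31 %) after it, arguing: “So the rate barely depends on substrate, which points to gas transfer as the limit.”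

The ash flask gives 10.3 % of target; blue is best, gaining 4.5 points against 2 points for teal, and reaches 14.8 %.

    gas phase ⇌ dissolved gas, rate k1*(csat - [dissolved gas]) (kL = 0.00730 s⁻¹)
    substrate + dissolved gas ⇌ target (K = 500 M⁻¹, k = 0.900 M⁻¹ s⁻¹)
    substrate → side product (k = 0.00250 s⁻¹)
    target ⇌ isomer of the product (K = 1.10, k = 6.00 × 10⁻⁴ s⁻¹)
    dissolved gas + target → over-reaction product (k = 0.630 M⁻¹ s⁻¹)

Held against 0.200 mM min⁻¹, the ash flask averages 0.129 mM min⁻¹ over its 8.0 min, less than the line, and blue multiplies its target by 1.44, against the forecast's 1.87. Its [dissolved gas] stands at 1.16 mM at 4.00 min, where the forecast put 0.08 mM. Read the same flask at 2.0 min instead: the rate 0.200 mM min⁻¹ gives 4.00 % of target, and that neighbour flask, with [dissolved gas] at 0.853 mM, holds 4.06 %.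

(The numbers in the tables were generated by integration with constants of no real substance; scatter was added.)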